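The runs were generated by integration for an exercise; noise was put on by code.

We follow one invariant through these flasks: each product takes up one partner, so c(partner) + c(catalyst intermediate B) + c(product) should stay at the charge of partner.

the same everywhere: free catalyst 50 mM
- teal: starting material 0.50 M; partner 0.38 M; protic impurity 0.025 M; run made earlier
- blue: starting material 1 M; partner 0.25 M; protic impurity 0.025 M; run made earlier
- east: starting material 0.50 M; partner 0.250 M; protic impurity 0.0250 M; time 1.5 h
- north-east: starting material 0.50 M; partner 0.250 M; protic impurity 0.0500 M; time 1.5 h

| run | time / min | product / % | catalyst intermediate A / % | starting material / % | catalyst intermediate B / % |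
|---|---|---|---|---|---|
| teal | 4.00 | 14.5 | 0.8 | 78.9 | 0 |
| teal | 8.00 | 27.2 | 1.1 | 67.4 | 0.2 |
| teal | 12.0 | 36.1 | 0.7 | 57.1 | 0 |
| teal | 20.0 | 49.6 | 0.7 | 44.1 | 0.3 |
| teal | 30.0 | 60.5 | 0.8 | 33.7 | 0.2 |
| teal | 50.0 | 69.7 | 1.0 | 24.1 | 0 |
| blue | 4.00 | 10.3 | 1.2 | 85.8 | 0.2 |
| blue | 8.00 | 17.1 | 1.7 | 78.8 | 0 |
| blue | 12.0 | 21.1 | 1.5 | 74.6 | 0 |
| blue | 20.0 | 23.6 | 1.7 | 71.1 | 0 |
| blue | 30.0 | 25.0 | 2.2 | 70.9 | 0 |
| blue | 50.0 | 25.0 | 2.2 | 70.7 | 0.6 |

(scatter of a reading: 0.3 percentage points)

- which of these there is most of at the end, counted by the starting material in it, east (starting material / catalyst intermediate A / catalyst intermediate B / product)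
- which of these there is most of at the end, counted by the starting material in it, north-east (starting material / catalyst intermediate A / catalyst intermediate B / product)
- how much there is at the end of the one of these that leads, in percent of the starting material charged: east
- how much there is at the end of the one of these that leads, in percent of the starting material charged: north-east

- the earlier runs were read with a standard deviation of 0.3 percentage points
- no earlier run changes the charge of protic impurity; that part of a forecast is a guess

1. Blue tests this. Its product stands at 25.0% at 30.0 min and 25.0% at 50.0 min, with starting material still at 70.7%, and 0.25 M of partner on 1 M of starting material allows 25.0%. Partner is the limiting reagent in blue.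

2. We name the partner ceiling: charged partner over charged starting material, as a percentage, 50.0% for east and north-east.

3. Teal is east's neighbour: both have the same charges of starting material, protic impurity and free catalyst, but teal has 0.38 M of partner against 0.250 M in east. Its ceiling is 76.0%, but its last reading has not arrived there. The gap falls from 26 percentage points at 20.0 min to 6.3 points at 50.0 min, one power of ten per 48.2 min. If east's gap shrinks at that pace, 1.5 h gives 1.87 powers of ten, leaving 1.36% of the gap. Our figure for east is product at 49.3%.

4. Teal's readings sum short by 5.20% at 50.0 min, against 5.00% for impurity over starting material. We read this as protic impurity taking its equivalent of starting material. North-east then has 90.0% of its starting material unquenched, more than the ceiling. No run varies the impurity, so our figure for north-east is a guess: product leading near 50.0%.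

5. The forecast agrees on east: product, 49.4% (47.5% to 50.2%). For north-east it differs from us: starting material, 89% (82% to 91%), reasoning that impurity matches catalyst, “so all catalyst dies”.

6. East ends with product at 50.0% beside starting material at 43.3%. North-east ends with product at 50.0% beside starting material at 38.4%.

    partner + catalyst intermediate A ⇌ catalyst intermediate B (K = 1.90 L mol⁻¹, k = 0.186 L mol⁻¹ s⁻¹)
    catalyst intermediate B → free catalyst + product (k = 1.04 s⁻¹)
    starting material + free catalyst ⇌ catalyst intermediate A (K = 0.990 L mol⁻¹, k = 0.0236 L mol⁻¹ s⁻¹)
    starting material + protic impurity → quenched substrate (k = 0.0303 L mol⁻¹ s⁻¹)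

In north-east, the forward step from starting material to catalyst intermediate A uses starting material at 0.78 times the rate of quenching at the start, and at 520 times the quenching rate of that moment at 0.159 h. At 0.750 h north-east holds protic impurity at 0% of its charge, quenched substrate at 10.0% of the starting material charged, and free catalyst at 84.2% of the catalyst charged. A further flask like north-east, with 0.062 M of partner, has a ceiling of 12.4% and ends with product at 12.4%.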